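**Retrosynthetic overview**

1. 21 ⇐ 20: the C12' isopropenyl group comes from a C12' methyl ketone by Wittig methylenation, so that no alkene is present in the oxidative step.
2. 20 ⇐ 18 (key): in ring A, O1 sits on C8a para to the C6 hydroxyl, and C4a is the only hydrogen-bearing carbon next to C8a. A chain bonded to C8a in phenol 18 therefore first gives O1–C8a (spiro five-membered ether 19), then C4 moves from C8a to C4a. Ring order: ring A is bought, the spiro ether ring forms, ring B arises from it by ring expansion.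
3. 18 ⇐ 15 + 2: C4–aryl bond by hydroboration and B-alkyl Suzuki coupling of a tertiary vinyl carbinol with 4-bromo-2,3,6-trimethylphenol.
4. 15 ⇐ 10: the prenyl end of a C18 ketal becomes the C2 carbinol by allylic oxidation, Sharpless epoxidation (sets C2), hydride opening, oxidation and methylenation.
5. 10 ⇐ 8 + 4 + 3: two copper-catalysed sp3–sp3 couplings join (S)-citronellyl bromide (C4'), (S)-3-bromo-2-methylpropan-1-ol (C8') and the ketal bromide (C10' to C13').

Key step: step 11

Remark: side-chain carbons are numbered C1' to C13' from C2. No bond at C4' or C8' is made or broken after steps 2 and 4. The descriptor of C8' reads S in the ketal, ketone and alkene compounds only because the C12' end outranks the C4' branch.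

**Step 1**
Reactants: 1 2,3,6-trimethylphenol
Product: 2 4-bromo-2,3,6-trimethylphenol
Conditions: NBS (1.0 equiv), MeCN, 0 to 20 °C
Reagents that add atoms: N-bromosuccinimide, O=C1CCC(=O)N1Br
Why: Electrophilic aromatic bromination; both ortho positions carry methyl groups, so bromine should enter the only free activated position, para to the hydroxyl.

**Step 2**
Reactants: 3 2-(2-bromoethyl)-2-methyl-1,3-dioxolane; 4 (S)-3-bromo-2-methylpropan-1-ol
Product: 6 (2R)-2-methyl-5-(2-methyl-1,3-dioxolan-2-yl)pentan-1-ol, via alkylmagnesium bromide 5 (not isolated)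
Conditions: Mg, THF, 25 °C (3 to 5, 2.3 equiv); 4, THF, −78 °C; Li2CuCl4 (3 mol%), −78 to 0 °C
Reagents that add atoms: none
Why: Copper-catalysed Grignard–alkyl bromide cross-coupling (Kochi–Schlosser type), in which the first equivalent of 5 turns the hydroxyl of 4 into its magnesium alkoxide and the second displaces the primary bromide, while the stereocentre of 4 (the future C8') is not touched.

**Step 3**
Reactants: 6 (2R)-2-methyl-5-(2-methyl-1,3-dioxolan-2-yl)pentan-1-ol
Product: 7 (2R)-2-methyl-5-(2-methyl-1,3-dioxolan-2-yl)pentyl 4-methylbenzenesulfonate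
Conditions: TsCl, Et3N, DMAP (cat.), CH2Cl2, 0 to 20 °C
Reagents that add atoms: p-toluenesulfonyl chloride, Cc1ccc(cc1)S(Cl)(=O)=O
Why: Sulfonylation of the primary alcohol under basic conditions gives the leaving group for the next coupling and leaves the ketal and the stereocentre alone.

**Step 4**
Reactants: 8 (6S)-8-bromo-2,6-dimethyloct-2-ene ((S)-citronellyl bromide); 7 (2R)-2-methyl-5-(2-methyl-1,3-dioxolan-2-yl)pentyl 4-methylbenzenesulfonate
Product: 10 2-methyl-2-[(4S,8R)-4,8,12-trimethyltridec-11-en-1-yl]-1,3-dioxolane, via citronellylmagnesium bromide 9 (not isolated)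
Conditions: Mg, THF, 40 °C (8 to 9, 1.5 equiv); 7, Li2CuCl4 (5 mol%), THF, −78 to 20 °C
Reagents that add atoms: none
Why: A second Li2CuCl4-catalysed sp3–sp3 Grignard coupling, now with a primary tosylate, joins C6' to C7'; C4' comes unchanged from 8 and C8' unchanged from 7.

**Step 5**
Reactants: 10 2-methyl-2-[(4S,8R)-4,8,12-trimethyltridec-11-en-1-yl]-1,3-dioxolane
Product: 11 (2E,6R,10S)-2,6,10-trimethyl-13-(2-methyl-1,3-dioxolan-2-yl)tridec-2-en-1-ol
Conditions: SeO2 (0.3 equiv), t-BuOOH (3 equiv, in decane), CH2Cl2, 20 °C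
Reagents that add atoms: selenium dioxide (oxygen carrier), O=[Se]=O; tert-butyl hydroperoxide (terminal oxidant), CC(C)(C)OO
Why: Riley allylic oxidation (ene reaction, then [2,3]-sigmatropic shift), which attacks the methyl group trans to the chain on the more substituted alkene carbon and should therefore give the (E)-allylic alcohol.

**Step 6**
Reactants: 11 (2E,6R,10S)-2,6,10-trimethyl-13-(2-methyl-1,3-dioxolan-2-yl)tridec-2-en-1-ol
Product: 12 [(2S,3S)-3-[(3R,7S)-3,7-dimethyl-10-(2-methyl-1,3-dioxolan-2-yl)decyl]-2-methyloxiran-2-yl]methanol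
Conditions: Ti(OiPr)4 (10 mol%), L-(+)-diethyl tartrate (12 mol%), t-BuOOH (2 equiv), 4 Å MS, CH2Cl2, −20 °C
Reagents that add atoms: tert-butyl hydroperoxide, CC(C)(C)OO
Why: Sharpless asymmetric epoxidation; with the L-(+)-tartrate ligand the oxygen is delivered to the face that gives the (2S,3S)-epoxide of an (E)-2-methylalk-2-en-1-ol, so the future C2 of the chroman is set under reagent control.

**Step 7**
Reactants: 12 [(2S,3S)-3-[(3R,7S)-3,7-dimethyl-10-(2-methyl-1,3-dioxolan-2-yl)decyl]-2-methyloxiran-2-yl]methanol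
Product: 13 (2R,6R,10S)-2,6,10-trimethyl-13-(2-methyl-1,3-dioxolan-2-yl)tridecane-1,2-diol
Conditions: LiAlH4, THF, 0 to 20 °C
Reagents that add atoms: none
Why: SN2 hydride opening of the trisubstituted epoxide at its less substituted carbon (the future C1') leaves the quaternary C–O bond intact, so the tertiary carbinol keeps the configuration set in step 6.

**Step 8**
Reactants: 13 (2R,6R,10S)-2,6,10-trimethyl-13-(2-methyl-1,3-dioxolan-2-yl)tridecane-1,2-diol
Product: 14 (2R,6R,10S)-2-hydroxy-2,6,10-trimethyl-13-(2-methyl-1,3-dioxolan-2-yl)tridecanal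
Conditions: (COCl)2, DMSO, CH2Cl2, −78 °C; Et3N, −78 to 0 °C
Reagents that add atoms: none
Why: Swern oxidation converts the primary hydroxyl into the aldehyde, the tertiary hydroxyl cannot be oxidised, and the quaternary alpha carbon cannot epimerise.

**Step 9**
Reactants: 14 (2R,6R,10S)-2-hydroxy-2,6,10-trimethyl-13-(2-methyl-1,3-dioxolan-2-yl)tridecanal
Product: 15 (3R,7R,11S)-3,7,11-trimethyl-14-(2-methyl-1,3-dioxolan-2-yl)tetradec-1-en-3-ol
Conditions: Ph3PCH3Br (3 equiv), KN(SiMe3)2 (2.9 equiv), THF, 0 to 20 °C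
Reagents that add atoms: methyltriphenylphosphonium bromide, C[P+](c1ccccc1)(c1ccccc1)c1ccccc1.[Br-]
Why: Wittig methylenation of the aldehyde with excess ylide (one equivalent is taken up by the free tertiary hydroxyl) gives the tertiary vinyl carbinol without touching a stereocentre.

**Step 10**
Reactants: 15 (3R,7R,11S)-3,7,11-trimethyl-14-(2-methyl-1,3-dioxolan-2-yl)tetradec-1-en-3-ol; 2 4-bromo-2,3,6-trimethylphenol
Product: 18 (6S,10R,14R)-14-hydroxy-16-(4-hydroxy-2,3,5-trimethylphenyl)-6,10,14-trimethylhexadecan-2-one, via B-alkyl-9-BBN adduct 16 (not isolated), via ketal phenol 17 (not isolated)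
Conditions: 9-BBN (1.5 equiv), THF, 0 to 20 °C; 2, Pd(OAc)2 (5 mol%), SPhos (10 mol%), K3PO4 (4 equiv), THF–H2O, 60 °C; 2 M HCl, THF, 20 °C
Reagents that add atoms: water, O
Why: Anti-Markovnikov hydroboration of the monosubstituted alkene, then B-alkyl Suzuki–Miyaura coupling with the aryl bromide (which reacts as its phenoxide, tolerated by the electron-rich SPhos ligand) forms the C4–aryl bond, and aqueous acid then hydrolyses the dioxolane to the C12' ketone.

**Step 11**
Reactants: 18 (6S,10R,14R)-14-hydroxy-16-(4-hydroxy-2,3,5-trimethylphenyl)-6,10,14-trimethylhexadecan-2-one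
Product: 20 (6S,10R)-13-[(2R)-6-hydroxy-2,5,7,8-tetramethyl-3,4-dihydro-2H-chromen-2-yl]-6,10-dimethyltridecan-2-one, via spirodienone 19 (not isolated)
Conditions: PhI(OAc)2 (1.05 equiv), (CF3)2CHOH, 0 °C; evaporate, CH2Cl2; BF3·OEt2 (3 equiv), −78 to −30 °C
Reagents that add atoms: none
Why: Proposed new method: PhI(OAc)2 in (CF3)2CHOH oxidises the phenol of 18 to a phenoxenium-type cation, which the tertiary hydroxyl traps at the para carbon in a 5-exo-trig closure (O1–C8a) to give spirodienone 19 as both epimers at the spiro carbon; BF3 then activates the dienone carbonyl, C4 shifts from C8a to the neighbouring C4a (new C4–C4a bond, five-membered ether expanded to six-membered ring B) and loss of the C4a proton restores ring A. The closest known reaction types are the trivalent-iodine spiroetherification of para-(hydroxyalkyl)phenols and the acid-promoted dienone–phenol rearrangement of 4,4-disubstituted cyclohexadienones with carbon migration; their combination on a spiro ether whose C2–O1 bond is tertiary has not been shown. Product 20 gains no stereocentre (the spiro centre of 19 vanishes on aromatisation) and C2 keeps its configuration because the C2–O1 bond is not broken at any point. The step needs migration of carbon and not of oxygen, which the lone pairs on O1 secure by stabilising the positive charge left on C8a, and migration to C4a and not to C8, which is secured because only the C4a adduct can rearomatise by proton loss while C8 carries a methyl group. Heterolysis of the tertiary C2–O1 bond is limited by the aprotic Lewis acid at low temperature, and the C12' ketone tolerates both the oxidant and BF3 (it binds one equivalent) where an isopropenyl group would not.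

**Step 12**
Reactants: 20 (6S,10R)-13-[(2R)-6-hydroxy-2,5,7,8-tetramethyl-3,4-dihydro-2H-chromen-2-yl]-6,10-dimethyltridecan-2-one
Product: 21 (2R)-2,5,7,8-tetramethyl-2-[(4R,8S)-4,8,12-trimethyltridec-12-en-1-yl]-3,4-dihydro-2H-chromen-6-ol
Conditions: Ph3PCH3Br (4 equiv), KN(SiMe3)2 (3.9 equiv), THF, 0 to 40 °C, argon
Reagents that add atoms: methyltriphenylphosphonium bromide, C[P+](c1ccccc1)(c1ccccc1)c1ccccc1.[Br-]
Why: Wittig methylenation of the methyl ketone; the first equivalent of ylide deprotonates the hindered phenol, whose phenoxide is inert, and the excess converts the ketone into the 1,1-disubstituted alkene.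

**Compound list**

1 | 2,3,6-trimethylphenol | Cc1ccc(C)c(C)c1O | starting material
2 | 4-bromo-2,3,6-trimethylphenol | Cc1cc(Br)c(C)c(C)c1O | intermediate
3 | 2-(2-bromoethyl)-2-methyl-1,3-dioxolane | CC1(CCBr)OCCO1 | starting material
4 | (S)-3-bromo-2-methylpropan-1-ol | BrC[C@@H](C)CO | starting material
5 | [2-(2-methyl-1,3-dioxolan-2-yl)ethyl]magnesium bromide | CC1(CC[Mg]Br)OCCO1 | intermediate
6 | (2R)-2-methyl-5-(2-methyl-1,3-dioxolan-2-yl)pentan-1-ol | CC1(CCC[C@@H](C)CO)OCCO1 | intermediate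
7 | (2R)-2-methyl-5-(2-methyl-1,3-dioxolan-2-yl)pentyl 4-methylbenzenesulfonate | CC1(CCC[C@@H](C)COS(=O)(=O)c2ccc(C)cc2)OCCO1 | intermediate
8 | (6S)-8-bromo-2,6-dimethyloct-2-ene ((S)-citronellyl bromide) | BrCC[C@@H](C)CCC=C(C)C | starting material
9 | [(3S)-3,7-dimethyloct-6-en-1-yl]magnesium bromide | Br[Mg]CC[C@@H](C)CCC=C(C)C | intermediate
10 | 2-methyl-2-[(4S,8R)-4,8,12-trimethyltridec-11-en-1-yl]-1,3-dioxolane | CC1(CCC[C@@H](C)CCC[C@@H](C)CCC=C(C)C)OCCO1 | intermediate
11 | (2E,6R,10S)-2,6,10-trimethyl-13-(2-methyl-1,3-dioxolan-2-yl)tridec-2-en-1-ol | CC1(CCC[C@@H](C)CCC[C@@H](C)CC/C=C(\C)CO)OCCO1 | intermediate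
12 | [(2S,3S)-3-[(3R,7S)-3,7-dimethyl-10-(2-methyl-1,3-dioxolan-2-yl)decyl]-2-methyloxiran-2-yl]methanol | CC1(CCC[C@@H](C)CCC[C@@H](C)CC[C@@H]2O[C@@]2(C)CO)OCCO1 | intermediate
13 | (2R,6R,10S)-2,6,10-trimethyl-13-(2-methyl-1,3-dioxolan-2-yl)tridecane-1,2-diol | CC1(CCC[C@@H](C)CCC[C@@H](C)CCC[C@](O)(C)CO)OCCO1 | intermediate
14 | (2R,6R,10S)-2-hydroxy-2,6,10-trimethyl-13-(2-methyl-1,3-dioxolan-2-yl)tridecanal | CC1(CCC[C@@H](C)CCC[C@@H](C)CCC[C@](O)(C)C=O)OCCO1 | intermediate
15 | (3R,7R,11S)-3,7,11-trimethyl-14-(2-methyl-1,3-dioxolan-2-yl)tetradec-1-en-3-ol | CC1(CCC[C@@H](C)CCC[C@@H](C)CCC[C@](O)(C)C=C)OCCO1 | intermediate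
16 | (3S,7R,11S)-1-(9-borabicyclo[3.3.1]nonan-9-yl)-3,7,11-trimethyl-14-(2-methyl-1,3-dioxolan-2-yl)tetradecan-3-ol (same spatial arrangement at the carbinol as in 15) | CC1(CCC[C@@H](C)CCC[C@@H](C)CCC[C@](O)(C)CCB2C3CCCC2CCC3)OCCO1 | intermediate
17 | 4-[(3R,7R,11S)-3-hydroxy-3,7,11-trimethyl-14-(2-methyl-1,3-dioxolan-2-yl)tetradecyl]-2,3,6-trimethylphenol | CC1(CCC[C@@H](C)CCC[C@@H](C)CCC[C@](O)(C)CCc2cc(C)c(O)c(C)c2C)OCCO1 | intermediate
18 | (6S,10R,14R)-14-hydroxy-16-(4-hydroxy-2,3,5-trimethylphenyl)-6,10,14-trimethylhexadecan-2-one | CC(=O)CCC[C@@H](C)CCC[C@@H](C)CCC[C@](O)(C)CCc1cc(C)c(O)c(C)c1C | intermediate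
19 | (2R)-2-[(4R,8S)-4,8-dimethyl-12-oxotridecyl]-2,6,7,9-tetramethyl-1-oxaspiro[4.5]deca-6,9-dien-8-one, both epimers at the spiro carbon C5 | CC(=O)CCC[C@@H](C)CCC[C@@H](C)CCC[C@]1(C)CCC2(O1)C=C(C)C(=O)C(C)=C2C | intermediate
20 | (6S,10R)-13-[(2R)-6-hydroxy-2,5,7,8-tetramethyl-3,4-dihydro-2H-chromen-2-yl]-6,10-dimethyltridecan-2-one | CC(=O)CCC[C@@H](C)CCC[C@@H](C)CCC[C@]1(C)CCc2c(C)c(O)c(C)c(C)c2O1 | intermediate
21 | (2R)-2,5,7,8-tetramethyl-2-[(4R,8S)-4,8,12-trimethyltridec-12-en-1-yl]-3,4-dihydro-2H-chromen-6-ol | C=C(C)CCC[C@@H](C)CCC[C@@H](C)CCC[C@]1(C)CCc2c(C)c(O)c(C)c(C)c2O1 | target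

**Step count**

Total steps: 12. Longest linear sequence: 11 steps (from 3 and 4 to 21, steps 2 to 12).

**Steps most likely to fail**

Step 11 (proposed new method). The tertiary C2–O1 bond of 19 may ionise under the Lewis acid, leading to elimination or loss of configuration. Oxygen may migrate instead of carbon, or left-over oxidant may attack the electron-rich chromanol. The fallback uses known chemistry, sets out from 15 and comes back at 20.
- Trimethylhydroquinone is O-methylated (Me2SO4, K2CO3, acetone) to 1,4-dimethoxy-2,3,5-trimethylbenzene F1 and brominated (NBS, MeCN) to 1-bromo-2,5-dimethoxy-3,4,6-trimethylbenzene F2.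
- Borane 16, made from 15 as in step 10, is coupled with F2 (Pd(OAc)2, SPhos, K3PO4, THF–H2O) to the dimethoxyarene carbinol F3.
- (NH4)2Ce(NO3)6 in aqueous MeCN should oxidise the arene to the quinone while the acidic medium frees the ketone, giving the hydroxyalkyl quinone F4.
- Hydrogenation (H2, Pd/C, EtOAc) to the hydroquinone F5 and acid-catalysed cyclodehydration (p-TsOH, toluene) should then give 20. In the tocopherol series this closure is known to keep the side-chain oxygen, and with it the configuration at C2.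

Step 5. The allylic oxidation may stall at partial conversion, over-oxidise to the enal, or cleave the ketal through the acidic selenium species. The fallback sets out from 10 and comes back at 11.
- Ozonolysis of the trisubstituted alkene (O3, CH2Cl2–MeOH, −78 °C; Me2S) gives the aldehyde F6.
- Wittig reaction with Ph3P=C(CH3)CO2Et (toluene, 80 °C) gives the (E)-2-methyl enoate F7.
- i-Bu2AlH (CH2Cl2, −78 °C) reduces F7 to 11.

Step 10. Oxidative addition to the electron-rich, ortho-methylated bromophenoxide may be slow, so that protodeboronation of the alkylborane wins. The fallback sets out from 15 and comes back at 18.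
- Mizoroki–Heck arylation of 15 with 2 (Pd(OAc)2, P(o-tolyl)3, Et3N, DMF, 100 °C) gives the (E)-styrenyl carbinol F8.
- Hydrogenation (H2, Pd/C, EtOAc) saturates the alkene to 17, and 2 M HCl in THF frees the ketone to give 18.

**Further compounds**

F1 | step 11 | 1,4-dimethoxy-2,3,5-trimethylbenzene | COc1cc(C)c(OC)c(C)c1C
F2 | step 11 | 1-bromo-2,5-dimethoxy-3,4,6-trimethylbenzene | COc1c(Br)c(C)c(OC)c(C)c1C
F3 | step 11 | (3R,7R,11S)-1-(2,5-dimethoxy-3,4,6-trimethylphenyl)-3,7,11-trimethyl-14-(2-methyl-1,3-dioxolan-2-yl)tetradecan-3-ol | CC1(CCC[C@@H](C)CCC[C@@H](C)CCC[C@](O)(C)CCc2c(C)c(OC)c(C)c(C)c2OC)OCCO1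
F4 | step 11 | 2-[(3R,7R,11S)-3-hydroxy-3,7,11-trimethyl-15-oxohexadecyl]-3,5,6-trimethylcyclohexa-2,5-diene-1,4-dione | CC(=O)CCC[C@@H](C)CCC[C@@H](C)CCC[C@](O)(C)CCC1=C(C)C(=O)C(C)=C(C)C1=O
F5 | step 11 | 2-[(3R,7R,11S)-3-hydroxy-3,7,11-trimethyl-15-oxohexadecyl]-3,5,6-trimethylbenzene-1,4-diol | CC(=O)CCC[C@@H](C)CCC[C@@H](C)CCC[C@](O)(C)CCc1c(C)c(O)c(C)c(C)c1O
F6 | step 5 | (4R,8S)-4,8-dimethyl-11-(2-methyl-1,3-dioxolan-2-yl)undecanal | CC1(CCC[C@@H](C)CCC[C@@H](C)CCC=O)OCCO1
F7 | step 5 | ethyl (2E,6R,10S)-2,6,10-trimethyl-13-(2-methyl-1,3-dioxolan-2-yl)tridec-2-enoate | CC1(CCC[C@@H](C)CCC[C@@H](C)CC/C=C(\C)C(=O)OCC)OCCO1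
F8 | step 10 | 4-[(1E,3R,7R,11S)-3-hydroxy-3,7,11-trimethyl-14-(2-methyl-1,3-dioxolan-2-yl)tetradec-1-en-1-yl]-2,3,6-trimethylphenol | CC1(CCC[C@@H](C)CCC[C@@H](C)CCC[C@](O)(C)/C=C/c2cc(C)c(O)c(C)c2C)OCCO1
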